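**Retrosynthetic overview**
1. Feature: the C4a–C8a bond shared by rings A and C is the enone C=C (C5=C6) of a 2-aryl-2,3-dihydro-4H-pyran-4-one. C5–C6–C7–C8, with O5, O7, the 6-prenyl and the 8-lavandulyl group, is the C1–C4 backbone of a 2-prenyl-4-lavandulyl acetoacetate.
2. Key disconnection: C8–C8a and C4a–C5. Ring A is annulated last, by cycloaddition–aromatisation of the 1-methoxy-1,3-bis(trimethylsilyloxy)diene onto the enantiopure pyranone. The pyranone carries a phenylsulfinyl group at C5 as activator and as syn-leaving group; a C5 halogen would sit syn to the non-acidic H-8a in the adduct and could not be lost cleanly.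
3. Ring order: B (purchased), then C (asymmetric hetero-Diels–Alder, sets C2), then A (key step). O1 stems from the pyranone and O5 from the ester carbon, so ring A can form in only one orientation.
4. The lavandulyl centre comes from an Evans deconjugative prenylation. The (R) centre of the target corresponds spatially to (S)-lavandulol, because the CIP ranking changes when CH2OH becomes CH2Ar.
5. The ring B phenols travel as TBS ethers. These activate ring B less than alkyl ethers and stabilise a C2 benzylic cation less. They are released with buffered fluoride in the last step.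

Key step: step 13

Assumption: the (S)-configured BINOL-type ligand on Ti(IV) is taken to direct the diene to the Si face of the aryl aldehyde, the sense usual for related carbonyl additions. If the first run shows the opposite sense, the equally available (R)-ligand is used and nothing else changes.

**Route**

Step 1
Reactants: 1 2,4-dihydroxybenzaldehyde
Product: 2 2,4-bis(tert-butyldimethylsilyloxy)benzaldehyde
Conditions: TBSCl (2.4 equiv), imidazole (5 equiv), DMF, rt
Reagents that add atoms: tert-butyldimethylsilyl chloride, CC(C)(C)[Si](C)(C)Cl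
Why: Imidazole-promoted silylation of both phenols is routine, and silyl ethers are chosen because they damp ring B towards the sulfur electrophile and peracid used later and can be removed with fluoride, without the acid or base that would cyclise the prenyl groups or open the flavanone.

Step 2
Reactants: 2 2,4-bis(tert-butyldimethylsilyloxy)benzaldehyde; 3 Danishefsky's diene [(E)-1-methoxy-3-(trimethylsilyloxy)buta-1,3-diene]
Product: 5 (2S)-2-[2,4-bis(tert-butyldimethylsilyloxy)phenyl]-2,3-dihydro-4H-pyran-4-one, via open-chain silylated aldol adduct 4 (not isolated)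
Conditions: (S)-H8-BINOL (22 mol %), Ti(OiPr)4 (20 mol %), 4 Å MS, PhMe, 0 °C; then TFA, CH2Cl2, 0 °C
Reagents that add atoms: none
Why: This is a catalytic asymmetric hetero-Diels–Alder reaction (Mukaiyama-aldol pathway on Ti–BINOL catalysts, then acid-induced oxa-Michael closure with loss of methanol) in which C2 is set by catalyst-controlled attack of the diene terminus on the Si face of the aldehyde, and the enantiomeric purity is to be checked by chiral HPLC before going on.

Step 3
Reactants: 5 (2S)-2-[2,4-bis(tert-butyldimethylsilyloxy)phenyl]-2,3-dihydro-4H-pyran-4-one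
Product: 7 (2S)-2-[2,4-bis(tert-butyldimethylsilyloxy)phenyl]-5-(phenylsulfanyl)-2,3-dihydro-4H-pyran-4-one, via 6-chloro-5-(phenylsulfanyl)tetrahydropyranone 6 (not isolated)
Conditions: PhSSPh (0.55 equiv), SO2Cl2 (0.55 equiv), CH2Cl2, 0 °C; add to 5, CH2Cl2, −78 → 0 °C; then Et3N (1.5 equiv)
Reagents that add atoms: benzenesulfenyl chloride, ClSc1ccccc1 (generated from diphenyl disulfide, c1ccc(cc1)SSc1ccccc1)
Why: In this electrophilic α-sulfenylation of a vinylogous ester by addition–elimination, the enol-ether carbon C5 is the most nucleophilic site, chloride captures the C6 oxocarbenium ion, and Et3N removes the now acidic H-5 to restore the enone without touching C2.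

Step 4
Reactants: 7 (2S)-2-[2,4-bis(tert-butyldimethylsilyloxy)phenyl]-5-(phenylsulfanyl)-2,3-dihydro-4H-pyran-4-one
Product: 8 (2S)-2-[2,4-bis(tert-butyldimethylsilyloxy)phenyl]-5-(phenylsulfinyl)-2,3-dihydro-4H-pyran-4-one (both sulfur epimers)
Conditions: mCPBA (1.0 equiv), NaHCO3, CH2Cl2, −78 → −30 °C
Reagents that add atoms: meta-chloroperbenzoic acid, O=C(OO)c1cccc(Cl)c1
Why: One equivalent of peracid at low temperature should oxidise the sulfide selectively to the sulfoxide, since sulfur is far more nucleophilic than the push–pull alkene or the silylated arene, and the new sulfur stereocentre is irrelevant because the group is expelled in step 13.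

Step 5
Reactants: 9 (S)-4-benzyl-1,3-oxazolidin-2-one; 10 3-methylbut-2-enoyl chloride (senecioyl chloride)
Product: 11 (4S)-4-benzyl-3-(3-methylbut-2-enoyl)-1,3-oxazolidin-2-one
Conditions: n-BuLi, THF, −78 °C; then 10, −78 → 0 °C
Reagents that add atoms: none
Why: N-Acylation of the lithiated Evans auxiliary with an acid chloride is standard.

Step 6
Reactants: 11 (4S)-4-benzyl-3-(3-methylbut-2-enoyl)-1,3-oxazolidin-2-one; 12 prenyl bromide (1-bromo-3-methylbut-2-ene)
Product: 13 (4S)-4-benzyl-3-[(2S)-5-methyl-2-(prop-1-en-2-yl)hex-4-enoyl]-1,3-oxazolidin-2-one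
Conditions: NaHMDS (1.05 equiv), THF, −78 °C; then 12, −78 → −40 °C; AcOH quench at −78 °C
Reagents that add atoms: none
Why: In this Evans asymmetric alkylation in its deconjugative form, γ-deprotonation of the s-cis enoyl imide gives the chelated (Z)-dienolate, which reacts at the α-carbon on the face opposite the benzyl group and so sets the (S) centre that becomes the lavandulyl stereocentre.

Step 7
Reactants: 13 (4S)-4-benzyl-3-[(2S)-5-methyl-2-(prop-1-en-2-yl)hex-4-enoyl]-1,3-oxazolidin-2-one
Product: 14 (S)-lavandulol [(2S)-5-methyl-2-(prop-1-en-2-yl)hex-4-en-1-ol]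
Conditions: LiBH4, MeOH (1 equiv), Et2O, 0 °C
Reagents that add atoms: none
Why: Reductive cleavage of the N-acyl oxazolidinone with borohydride is essentially non-basic, so the allylic α-centre should neither epimerise nor move into conjugation, and the auxiliary is recovered.

Step 8
Reactants: 14 (S)-lavandulol
Product: 15 (S)-lavandulyl iodide [(3S)-3-(iodomethyl)-2,6-dimethylhepta-1,5-diene]
Conditions: I2, PPh3, imidazole, CH2Cl2, 0 °C
Reagents that add atoms: iodine, II
Why: Appel-type iodination (Garegg–Samuelsson conditions) is an SN2 displacement at the primary carbon and leaves the adjacent stereocentre untouched.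

Step 9
Reactants: 16 methyl acetoacetate; 12 prenyl bromide
Product: 17 methyl 2-acetyl-5-methylhex-4-enoate (racemic)
Conditions: NaH (1.0 equiv), 16 (1.3 equiv), THF, 0 °C; then 12, 0 °C → rt
Reagents that add atoms: none
Why: This is a classical acetoacetic ester alkylation with a reactive allylic bromide, and the slight excess of 16 suppresses double alkylation.

Step 10
Reactants: 17 methyl 2-acetyl-5-methylhex-4-enoate; 15 (S)-lavandulyl iodide
Product: 18 methyl (6S)-9-methyl-2-(3-methylbut-2-en-1-yl)-3-oxo-6-(prop-1-en-2-yl)dec-8-enoate (C2 epimers)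
Conditions: 17 (1.6 equiv), NaH, THF, 0 °C; n-BuLi, 0 °C; then 15, 0 °C → rt; aq. NH4Cl
Reagents that add atoms: none
Why: In this Weiler-type dianion alkylation the γ-carbanion is by far the more nucleophilic site and displaces the primary iodide by SN2 without touching the neighbouring stereocentre, and prenylating first spares the chiral iodide one step and excludes later α,α-dialkylation.

Step 11
Reactants: 18 methyl (6S)-9-methyl-2-(3-methylbut-2-en-1-yl)-3-oxo-6-(prop-1-en-2-yl)dec-8-enoate
Product: 19 methyl (6S)-9-methyl-2-(3-methylbut-2-en-1-yl)-6-(prop-1-en-2-yl)-3-(trimethylsilyloxy)deca-2,8-dienoate (E/Z mixture at C2=C3)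
Conditions: TMSCl (1.8 equiv), Et3N (1.6 equiv), PhMe, rt; filtration under argon
Reagents that add atoms: trimethylsilyl chloride, C[Si](C)(C)Cl
Why: O-Silylation of the enolisable β-keto ester with amine and chlorosilane is the first stage of the standard preparation of Chan-type dienes, and the enol ether geometry is irrelevant.

Step 12
Reactants: 19 methyl (6S)-9-methyl-2-(3-methylbut-2-en-1-yl)-6-(prop-1-en-2-yl)-3-(trimethylsilyloxy)deca-2,8-dienoate
Product: 20 (3Z,6R)-1-methoxy-9-methyl-2-(3-methylbut-2-en-1-yl)-6-(prop-1-en-2-yl)-1,3-bis(trimethylsilyloxy)deca-1,3,8-triene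
Conditions: LDA (1.3 equiv), THF, −78 °C; TMSCl (1.5 equiv), −78 °C → rt; hexane, filtration under argon, used crude
Reagents that add atoms: trimethylsilyl chloride, C[Si](C)(C)Cl
Why: γ-Deprotonation of the silyloxy enoate and O-silylation of the extended ester enolate form the second stage of the Chan-diene preparation, and the kinetically formed C3=C4 bond is expected to be Z, which turns the lavandulyl chain outward in the s-cis conformer.

Step 13
Reactants: 8 (2S)-2-[2,4-bis(tert-butyldimethylsilyloxy)phenyl]-5-(phenylsulfinyl)-2,3-dihydro-4H-pyran-4-one; 20 (3Z,6R)-1-methoxy-9-methyl-2-(3-methylbut-2-en-1-yl)-6-(prop-1-en-2-yl)-1,3-bis(trimethylsilyloxy)deca-1,3,8-triene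
Product: 23 kushenol B 2',4'-bis(TBS) ether [(2S)-2-[2,4-bis(tert-butyldimethylsilyloxy)phenyl]-5,7-dihydroxy-8-[(2R)-5-methyl-2-(prop-1-en-2-yl)hex-4-en-1-yl]-6-(3-methylbut-2-en-1-yl)chroman-4-one], via cis-fused cycloadduct 21 (not isolated), via aromatised bis-TMS ether 22 (not isolated)
Conditions: 20 (1.5 equiv), ZnBr2 (1.1 equiv), 4 Å MS, CH2Cl2, −40 → 0 °C; pyridine, then 40 °C; citric acid, MeOH–THF, 0 °C
Reagents that add atoms: none
Why: Proposed new method: ZnBr2 should bridge the C4 carbonyl and sulfinyl oxygens of 8 and turn the donor-substituted C5=C6 bond into a strong acceptor at C6 (future C8a), so that the most nucleophilic diene terminus C4 (lavandulyl-bearing, future C8) bonds there and the ketene-acetal carbon C1 (future C5) bonds to the sulfinyl-bearing carbon (future C4a), closing ring A either by a highly asynchronous [4+2] cycloaddition or by Mukaiyama–Michael addition followed by 6-exo-trig attack of the α-sulfinyl zinc enolate on the silylated ester carbon. In the cis-fused adduct 21 the sulfinyl group and H-8a are syn, which is the geometry of the thermal Ei elimination, so PhSOH should leave on warming to create C4a=C8a, the resulting 1,4-cyclohexadiene should lose methanol across C5/C8 to give 22, and the aryl TMS ethers fall off in the citric acid work-up. A sulfoxide is preferred to a halogen as nucleofuge because H-8a is not α to any carbonyl and lies syn to the C4a substituent, which shuts both the E1cB and the anti-E2 route to HX and would leave a tertiary 2-halo-1,3-diketone free to transfer halonium or to contract in a Favorskii manner. The closest known reaction types are the domino Diels–Alder/sulfoxide elimination of 2-sulfinylquinones and 2-sulfinylenones with oxygenated silyloxydienes, conjugate addition–sulfoxide elimination on 3-sulfinylchromones, and Lewis-acid-mediated attack of 1,3-bis(silyloxy)dienes through C4 on chromones; the new elements are the dihydropyranone as 2π partner and the fully substituted diene. No lasting stereocentre is formed, since C4a, C5, C8 and C8a all end up sp2, while C2 and the lavandulyl centre are spectators because the mechanism breaks no bond to either, even if O1–C8a should open and reclose. The step needs regio- and chemoselectivity: the first follows from the matched polarity (C8a δ+, diene C4 δ−), and the second from the prenyl group on C6, which keeps the competing [3+3] aldol closure of C6 onto C4=O from aromatising, and from the Z enol silane, which lets the hindered diene reach its s-cis form.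

Step 14
Reactants: 23 kushenol B 2',4'-bis(TBS) ether
Product: 24 kushenol B [(2S)-2-(2,4-dihydroxyphenyl)-5,7-dihydroxy-8-[(2R)-5-methyl-2-(prop-1-en-2-yl)hex-4-en-1-yl]-6-(3-methylbut-2-en-1-yl)chroman-4-one]
Conditions: Et3N·3HF (6 equiv), THF, 0 °C → rt; pH 5 buffer work-up
Reagents that add atoms: none
Why: Aryl silyl ethers are cleaved fast by fluoride, and the weakly acidic medium should prevent both phenoxide-triggered opening to the chalcone (loss of C2 configuration) and acid-catalysed chroman formation from the prenyl and lavandulyl olefins.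

**Compound list**
1 | 2,4-dihydroxybenzaldehyde | O=Cc1ccc(O)cc1O | starting material
2 | 2,4-bis(tert-butyldimethylsilyloxy)benzaldehyde | O=Cc1ccc(O[Si](C)(C)C(C)(C)C)cc1O[Si](C)(C)C(C)(C)C | intermediate
3 | Danishefsky's diene | CO/C=C/C(=C)O[Si](C)(C)C | starting material
4 | (1E,5S)-5-[2,4-bis(tert-butyldimethylsilyloxy)phenyl]-1-methoxy-5-(trimethylsilyloxy)pent-1-en-3-one (not isolated) | CO/C=C/C(=O)C[C@H](O[Si](C)(C)C)c1ccc(O[Si](C)(C)C(C)(C)C)cc1O[Si](C)(C)C(C)(C)C | intermediate
5 | (2S)-2-[2,4-bis(tert-butyldimethylsilyloxy)phenyl]-2,3-dihydro-4H-pyran-4-one | O=C1C=CO[C@H](c2ccc(O[Si](C)(C)C(C)(C)C)cc2O[Si](C)(C)C(C)(C)C)C1 | intermediate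
6 | (2S)-2-aryl-6-chloro-5-(phenylsulfanyl)tetrahydropyran-4-one, C5/C6 undefined (not isolated) | O=C1C(Sc2ccccc2)C(Cl)O[C@H](c2ccc(O[Si](C)(C)C(C)(C)C)cc2O[Si](C)(C)C(C)(C)C)C1 | intermediate
7 | (2S)-2-[2,4-bis(tert-butyldimethylsilyloxy)phenyl]-5-(phenylsulfanyl)-2,3-dihydro-4H-pyran-4-one | O=C1C(Sc2ccccc2)=CO[C@H](c2ccc(O[Si](C)(C)C(C)(C)C)cc2O[Si](C)(C)C(C)(C)C)C1 | intermediate
8 | (2S)-2-[2,4-bis(tert-butyldimethylsilyloxy)phenyl]-5-(phenylsulfinyl)-2,3-dihydro-4H-pyran-4-one, both sulfur epimers | O=C1C(S(=O)c2ccccc2)=CO[C@H](c2ccc(O[Si](C)(C)C(C)(C)C)cc2O[Si](C)(C)C(C)(C)C)C1 | intermediate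
9 | (S)-4-benzyl-1,3-oxazolidin-2-one | O=C1N[C@@H](Cc2ccccc2)CO1 | starting material
10 | 3-methylbut-2-enoyl chloride | CC(C)=CC(=O)Cl | starting material
11 | (4S)-4-benzyl-3-(3-methylbut-2-enoyl)-1,3-oxazolidin-2-one | CC(C)=CC(=O)N1[C@@H](Cc2ccccc2)COC1=O | intermediate
12 | prenyl bromide | CC(C)=CCBr | starting material
13 | (4S)-4-benzyl-3-[(2S)-5-methyl-2-(prop-1-en-2-yl)hex-4-enoyl]-1,3-oxazolidin-2-one | C=C(C)[C@H](CC=C(C)C)C(=O)N1[C@@H](Cc2ccccc2)COC1=O | intermediate
14 | (S)-lavandulol | C=C(C)[C@H](CC=C(C)C)CO | intermediate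
15 | (S)-lavandulyl iodide | C=C(C)[C@H](CC=C(C)C)CI | intermediate
16 | methyl acetoacetate | COC(=O)CC(C)=O | starting material
17 | methyl 2-acetyl-5-methylhex-4-enoate (racemic) | COC(=O)C(CC=C(C)C)C(C)=O | intermediate
18 | methyl (6S)-9-methyl-2-(3-methylbut-2-en-1-yl)-3-oxo-6-(prop-1-en-2-yl)dec-8-enoate (C2 epimers) | C=C(C)[C@H](CC=C(C)C)CCC(=O)C(CC=C(C)C)C(=O)OC | intermediate
19 | methyl (6S)-9-methyl-2-(3-methylbut-2-en-1-yl)-6-(prop-1-en-2-yl)-3-(trimethylsilyloxy)deca-2,8-dienoate (E/Z) | C=C(C)[C@H](CC=C(C)C)CCC(O[Si](C)(C)C)=C(CC=C(C)C)C(=O)OC | intermediate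
20 | (3Z,6R)-1-methoxy-9-methyl-2-(3-methylbut-2-en-1-yl)-6-(prop-1-en-2-yl)-1,3-bis(trimethylsilyloxy)deca-1,3,8-triene | C=C(C)[C@H](CC=C(C)C)C/C=C(\O[Si](C)(C)C)C(CC=C(C)C)=C(OC)O[Si](C)(C)C | intermediate
21 | cis-fused [4+2] adduct of 8 and 20, transient centres C4a, C5, C8, C8a and S undefined (not isolated) | C=C(C)[C@H](CC=C(C)C)CC1C(O[Si](C)(C)C)=C(CC=C(C)C)C(OC)(O[Si](C)(C)C)C2(S(=O)c3ccccc3)C(=O)C[C@@H](c3ccc(O[Si](C)(C)C(C)(C)C)cc3O[Si](C)(C)C(C)(C)C)OC12 | intermediate
22 | kushenol B 2',4'-bis(TBS) 5,7-bis(TMS) ether (not isolated) | C=C(C)[C@H](CC=C(C)C)Cc1c(O[Si](C)(C)C)c(CC=C(C)C)c(O[Si](C)(C)C)c2c1O[C@H](c1ccc(O[Si](C)(C)C(C)(C)C)cc1O[Si](C)(C)C(C)(C)C)CC2=O | intermediate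
23 | kushenol B 2',4'-bis(TBS) ether | C=C(C)[C@H](CC=C(C)C)Cc1c(O)c(CC=C(C)C)c(O)c2c1O[C@H](c1ccc(O[Si](C)(C)C(C)(C)C)cc1O[Si](C)(C)C(C)(C)C)CC2=O | intermediate
24 | kushenol B | C=C(C)[C@H](CC=C(C)C)Cc1c(O)c(CC=C(C)C)c(O)c2c1O[C@H](c1ccc(O)cc1O)CC2=O | target

**Step count**
- Total steps: 14.
- Longest linear sequence: 9 steps (5, 6, 7, 8, 10, 11, 12, 13, 14).

**Steps most likely to fail**

1. Step 13 (Proposed new method).
- What may go wrong: the reaction may stall after the first C–C bond, when silyl transfer quenches the zwitterion. Ring C may open by retro-oxa-Michael reaction, or ionise at the benzylic C2 under the Lewis acid, with erosion of configuration. The hindered diene may also be protodesilylated faster than it adds.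
- Fallback (sets out from 5 and 20, returns at 23): the two bonds are made one after the other by known reaction types. Pyranone 5 needs no C5 substituent here. It is activated with TMSOTf (CH2Cl2, −78 °C) as its 4-silyloxy oxocarbenium ion and takes up 20 through C4 in a Mukaiyama–Michael addition. This is known for 1,3-bis(silyloxy)dienes with chromones and for silyl ketene acetals with dihydropyranones. A pyridine quench keeps both silyl groups and gives the bis-silylated Michael adduct F1. Saegusa–Ito oxidation (Pd(OAc)2, MeCN) acts on the ring enol silane, whose only β-hydrogen is H-8a. Mild hydrolysis of the side-chain enol silane then restores the vinylogous ester and gives the 6-substituted dihydropyranone keto ester F2, a ring-C-locked 3,5,7-trioxo ester. Its biomimetic Claisen cyclisation (DBU, dry PhMe, 0 °C → rt, short contact) gives 23: deprotonation at C8 makes C4a nucleophilic, 6-exo-trig attack on the ester follows, then loss of methanol and tautomerisation. F2 is also what step 13 would deliver if it stopped after addition and sulfoxide loss, so the last operation can rescue such material.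

2. Step 10.
- What may go wrong: the strongly basic dianion may remove the allylic β-hydrogen of the β-branched iodide (E2 to a conjugated diene) faster than the hindered SN2 displacement proceeds.
- Fallback (sets out from 15, returns at 18): the chain is extended with a much less basic nucleophile, and the β-keto ester is assembled by acylation instead of alkylation. Iodide 15 alkylates sodium dimethyl malonate (NaH, THF–DMF, 50 °C) to give dimethyl (R)-lavandulylmalonate F3. Saponification (KOH, aq. MeOH) and thermal decarboxylation (pyridine, reflux) give (4S)-7-methyl-4-(prop-1-en-2-yl)oct-6-enoic acid F4. Activation with CDI and reaction with the magnesium enolate of potassium methyl malonate (MgCl2, Et3N; Masamune–Brooks homologation) give methyl (6S)-9-methyl-3-oxo-6-(prop-1-en-2-yl)dec-8-enoate F5. This is prenylated at C2 with 12 (K2CO3, acetone) to give 18.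

3. Step 2.
- What may go wrong: the electron-rich, ortho-substituted aldehyde may react sluggishly and with eroded facial selectivity on the catalyst.
- Fallback (sets out from 2, returns at 5): C2 is set by a stoichiometric chiral reagent. Brown allylation of 2 with (−)-Ipc2B(allyl), prepared from (+)-α-pinene (Et2O, −78 °C, ethanolamine work-up), gives the (S)-homoallylic alcohol F6. This reagent is known to give the (S) alcohol from aryl aldehydes. Wacker–Tsuji oxidation (PdCl2, CuCl, O2, DMF–H2O) gives the (S)-β-hydroxy methyl ketone F7. Condensation with DMF dimethyl acetal gives the (S)-hydroxy enaminone F8, which closes to 5 with TFA by oxa-Michael addition and loss of the amine.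

**Further compounds**
F1 | step 13 | methyl 2-(3-methylbut-2-enyl)-3-(trimethylsilyloxy)-4-[(6S)-6-aryl-4-(trimethylsilyloxy)-5,6-dihydro-2H-pyran-2-yl]-4-lavandulylbut-2-enoate (bis-silylated Michael adduct) | C=C(C)[C@H](CC=C(C)C)CC(C(O[Si](C)(C)C)=C(CC=C(C)C)C(=O)OC)C1C=C(O[Si](C)(C)C)C[C@@H](c2ccc(O[Si](C)(C)C(C)(C)C)cc2O[Si](C)(C)C(C)(C)C)O1
F2 | step 13 | 6-substituted (2S)-2-aryl-2,3-dihydro-4H-pyran-4-one keto ester | C=C(C)[C@H](CC=C(C)C)CC(C(=O)C(CC=C(C)C)C(=O)OC)C1=CC(=O)C[C@@H](c2ccc(O[Si](C)(C)C(C)(C)C)cc2O[Si](C)(C)C(C)(C)C)O1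
F3 | step 10 | dimethyl 2-[(2R)-5-methyl-2-(prop-1-en-2-yl)hex-4-en-1-yl]malonate | C=C(C)[C@H](CC=C(C)C)CC(C(=O)OC)C(=O)OC
F4 | step 10 | (4S)-7-methyl-4-(prop-1-en-2-yl)oct-6-enoic acid | C=C(C)[C@H](CC=C(C)C)CCC(=O)O
F5 | step 10 | methyl (6S)-9-methyl-3-oxo-6-(prop-1-en-2-yl)dec-8-enoate | C=C(C)[C@H](CC=C(C)C)CCC(=O)CC(=O)OC
F6 | step 2 | (1S)-1-[2,4-bis(tert-butyldimethylsilyloxy)phenyl]but-3-en-1-ol | C=CC[C@H](O)c1ccc(O[Si](C)(C)C(C)(C)C)cc1O[Si](C)(C)C(C)(C)C
F7 | step 2 | (4S)-4-[2,4-bis(tert-butyldimethylsilyloxy)phenyl]-4-hydroxybutan-2-one | CC(=O)C[C@H](O)c1ccc(O[Si](C)(C)C(C)(C)C)cc1O[Si](C)(C)C(C)(C)C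
F8 | step 2 | (1E,5S)-5-[2,4-bis(tert-butyldimethylsilyloxy)phenyl]-1-(dimethylamino)-5-hydroxypent-1-en-3-one | CN(C)/C=C/C(=O)C[C@H](O)c1ccc(O[Si](C)(C)C(C)(C)C)cc1O[Si](C)(C)C(C)(C)C
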